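**Retrosynthetic overview**
1. Key disconnection: the C6–O diaryl ether bond joining the 7-methoxyflavone half (half A) to the 4'-oxygen of the apigenin half (half B). It is the only skeletal bond made.
2. Both halves go back to one feedstock, apigenin (1). Half A is 1 → genkwanin (2) → its 4'-O-benzyl ether (3). Half B is 1 → its 7-O-benzyl ether (4).
3. Union: the C6–H of 3 is turned in the flask into a mesityl-λ3-iodane (5, then 6). Copper catalysis then exchanges it for the 4'-oxygen of 4 to give dibenzyl ether 7.
4. End game: one hydrogenolysis frees both phenols, 7 → isocryptomerin (8).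
5. Ring order: no ring is built. All six rings (A, B and C of each half) arrive intact in 1.

Assumption: the target SMILES has no stereocentre and the diaryl ether axis rotates freely. The target is therefore one achiral compound, and no step creates or needs stereocontrol.

**Step 1**
Reactants: 1 apigenin
Product: 2 genkwanin (apigenin 7-O-methyl ether)
Conditions: MeI (1.05 equiv), K2CO3 (1.0 equiv), DMF, 0 °C → rt
Reagents that add atoms: iodomethane, CI
Why: Williamson ether synthesis under acidity control: the 7-OH (para to the C4 carbonyl, pKa about 7) is the most acidic phenol and is alkylated first by the limiting MeI, while the 5-OH is locked in a hydrogen bond to C4=O.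

**Step 2**
Reactants: 2 genkwanin
Product: 3 4'-O-benzylgenkwanin
Conditions: BnBr (1.2 equiv), K2CO3 (1.5 equiv), DMF, rt
Reagents that add atoms: benzyl bromide, BrCc1ccccc1
Why: Williamson ether synthesis: the 4'-OH is the only unchelated phenol left, and the chelated 5-OH does not alkylate at room temperature.

**Step 3**
Reactants: 1 apigenin
Product: 4 7-O-benzylapigenin
Conditions: BnBr (1.05 equiv), K2CO3 (1.0 equiv), DMF, 0 °C → rt
Reagents that add atoms: benzyl bromide, BrCc1ccccc1
Why: Williamson ether synthesis with the same acidity-controlled 7-OH selectivity as in step 1, which leaves the 4'-OH free as the later nucleophile and the 5-OH chelated.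

**Step 4**
Reactants: 3 4'-O-benzylgenkwanin; 4 7-O-benzylapigenin
Product: 7 di-O-benzylisocryptomerin (half A 4'-OBn; half B 7-OBn), via iodonium acetate 5 (not isolated), via iodonium phenolate 6 (not isolated)
Conditions: MesI(OAc)2 (1.0 equiv), HFIP, 0 °C → rt; strip HFIP/AcOH with toluene; then 4 (1.2 equiv), Cu(MeCN)4PF6 (10 mol %), 4 Å MS, DMF, 40 °C
Reagents that add atoms: iodomesitylene diacetate, CC(=O)OI(OC(C)=O)c1c(C)cc(C)cc1C (its mesityl-iodine unit and one acetate are carried only by 5 and 6 and are gone again in 7)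
Why: Proposed new method: a one-pot dehydrogenative C6–H/O–H diaryl ether coupling through a transient ortho-iodonio phenolate, not yet described for a flavone or for aryloxide transfer to such a zwitterion. HFIP activates MesI(OAc)2 by hydrogen bonding, and the phloroglucinol-type ring A of 3 attacks trivalent iodine at C6, the carbon that iodine electrophiles choose in 5-hydroxy-7-alkoxyflavones, to give 5; the chelated, acyl-deactivated 5-OH resists oxidative dearomatisation and the only easily oxidised phenol is benzyl-capped. Loss of AcOH gives zwitterion 6, stabilised by an O5···I contact that a C8 isomer cannot have. Monovalent copper bound at O5 then inserts into the neighbouring flavonyl–I bond rather than the mesityl–I bond (equivalently, it expels MesI to give a copper quinoid carbene). The free 4'-OH of 4 binds, and C–O reductive elimination from trivalent copper (or O–H insertion with a rearomatising proton shift to O5) gives 7. The 5-olate is the internal proton acceptor, so no external base is needed and both chelated 5-OH groups stay silent. The hindered, electron-rich mesityl group suppresses its own transfer and the thermal iodine-to-oxygen aryl shift of such zwitterions. Closest known reaction types: copper-catalysed C–H amination of electron-rich arenes via in situ aryl(mesityl)-λ3-iodanes, O-arylation of phenols with diaryliodonium salts, and metal-catalysed O–H insertion of iodonium ylides.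

**Step 5**
Reactants: 7 di-O-benzylisocryptomerin
Product: 8 isocryptomerin
Conditions: H2 (1 atm), 10% Pd/C, THF–MeOH, rt
Reagents that add atoms: none
Why: Heterogeneous catalytic hydrogenolysis cleaves both benzylic C–O bonds, while the aryl-conjugated C2=C3 bonds, the diaryl ether and the aryl methyl ether are inert at one atmosphere.

**Compound list**
1 | apigenin, 5,7-dihydroxy-2-(4-hydroxyphenyl)-4H-chromen-4-one | O=c1cc(-c2ccc(O)cc2)oc2cc(O)cc(O)c12 | starting material
2 | genkwanin, 5-hydroxy-2-(4-hydroxyphenyl)-7-methoxy-4H-chromen-4-one | COc1cc(O)c2c(=O)cc(-c3ccc(O)cc3)oc2c1 | intermediate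
3 | 4'-O-benzylgenkwanin, 2-[4-(benzyloxy)phenyl]-5-hydroxy-7-methoxy-4H-chromen-4-one | COc1cc(O)c2c(=O)cc(-c3ccc(OCc4ccccc4)cc3)oc2c1 | intermediate
4 | 7-O-benzylapigenin, 7-(benzyloxy)-5-hydroxy-2-(4-hydroxyphenyl)-4H-chromen-4-one | O=c1cc(-c2ccc(O)cc2)oc2cc(OCc3ccccc3)cc(O)c12 | intermediate
5 | {2-[4-(benzyloxy)phenyl]-5-hydroxy-7-methoxy-4-oxo-4H-chromen-6-yl}(2,4,6-trimethylphenyl)iodonium acetate | COc1cc2oc(-c3ccc(OCc4ccccc4)cc3)cc(=O)c2c(O)c1[I+]c1c(C)cc(C)cc1C.CC(=O)[O-] | intermediate
6 | 2-[4-(benzyloxy)phenyl]-7-methoxy-4-oxo-6-[(2,4,6-trimethylphenyl)iodonio]-4H-chromen-5-olate | COc1cc2oc(-c3ccc(OCc4ccccc4)cc3)cc(=O)c2c([O-])c1[I+]c1c(C)cc(C)cc1C | intermediate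
7 | di-O-benzylisocryptomerin, 6-{4-[7-(benzyloxy)-5-hydroxy-4-oxo-4H-chromen-2-yl]phenoxy}-2-[4-(benzyloxy)phenyl]-5-hydroxy-7-methoxy-4H-chromen-4-one | COc1cc2oc(-c3ccc(OCc4ccccc4)cc3)cc(=O)c2c(O)c1Oc1ccc(-c2cc(=O)c3c(O)cc(OCc4ccccc4)cc3o2)cc1 | intermediate
8 | isocryptomerin, 6-[4-(5,7-dihydroxy-4-oxo-4H-chromen-2-yl)phenoxy]-5-hydroxy-2-(4-hydroxyphenyl)-7-methoxy-4H-chromen-4-one | COc1cc2oc(-c3ccc(O)cc3)cc(=O)c2c(O)c1Oc1ccc(-c2cc(=O)c3c(O)cc(O)cc3o2)cc1 | target

**Total step count:** 5. **Longest linear sequence:** 4 (steps 1, 2, 4, 5).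

**Three steps most likely to fail**

Step 4 (the proposed new step). It can fail in four ways:
- iodine attack at C8 instead of C6;
- oxidative damage to ring A;
- mesityl transfer to 4;
- capture of adventitious water.

The fallback uses only known chemistry. It sets out from 3 (and uses 4 from step 3) and comes back to the route at 8. N-Iodosuccinimide in DMF at rt iodinates 5-hydroxy-7-alkoxyflavones ortho to the free 5-OH and gives 6-iodo-4'-O-benzylgenkwanin F1. BnBr, K2CO3, DMF at 70 °C caps the chelated 5-OH and gives 5,4'-di-O-benzyl-6-iodogenkwanin F2. An Ullmann diaryl ether coupling of F2 with 4 (CuI, picolinic acid, K3PO4, DMSO, 100 °C) gives tri-O-benzylisocryptomerin F3. The hydrogenolysis conditions of step 5 then remove all three benzyl groups and deliver 8. The detour costs two extra steps.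

Step 1. Methylation may spill over to the 4'-OH, and the mono- and dimethyl ethers are hard to separate. The fallback replaces acidity control by a protect-and-unmask sequence. It sets out from 1 and comes back at 2. Ac2O in pyridine gives apigenin triacetate F4. PhSH with imidazole in NMP at 0 °C removes only the most electrophilic 7-acetate and gives 5,4'-di-O-acetylapigenin F5. A Mitsunobu methylation (MeOH, PPh3, DIAD, THF) of the single free phenol gives 5,4'-di-O-acetylgenkwanin F6. Catalytic K2CO3 in MeOH transesterifies both acetates and gives 2.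

Step 5. Poor solubility of 7 and 8, catalyst poisoning by traces of iodomesitylene, or partial reduction of a C2=C3 bond could spoil the hydrogenolysis. The fallback is non-reductive. It sets out from 7 and comes back at 8. BCl3 with pentamethylbenzene in CH2Cl2 at −78 °C ionises the benzyl ethers, and the arene traps the benzyl cations by Friedel–Crafts alkylation. The 7-methoxy group is not peri to a carbonyl and survives. New compounds on this way: none F0.

**Further compounds**
F1 | step 4 | 6-iodo-4'-O-benzylgenkwanin, 2-[4-(benzyloxy)phenyl]-5-hydroxy-6-iodo-7-methoxy-4H-chromen-4-one | COc1cc2oc(-c3ccc(OCc4ccccc4)cc3)cc(=O)c2c(O)c1I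
F2 | step 4 | 5,4'-di-O-benzyl-6-iodogenkwanin, 5-(benzyloxy)-2-[4-(benzyloxy)phenyl]-6-iodo-7-methoxy-4H-chromen-4-one | COc1cc2oc(-c3ccc(OCc4ccccc4)cc3)cc(=O)c2c(OCc5ccccc5)c1I
F3 | step 4 | tri-O-benzylisocryptomerin, 5-(benzyloxy)-6-{4-[7-(benzyloxy)-5-hydroxy-4-oxo-4H-chromen-2-yl]phenoxy}-2-[4-(benzyloxy)phenyl]-7-methoxy-4H-chromen-4-one | COc1cc2oc(-c3ccc(OCc4ccccc4)cc3)cc(=O)c2c(OCc5ccccc5)c1Oc1ccc(-c2cc(=O)c3c(O)cc(OCc4ccccc4)cc3o2)cc1
F4 | step 1 | apigenin triacetate | CC(=O)Oc1ccc(-c2cc(=O)c3c(OC(C)=O)cc(OC(C)=O)cc3o2)cc1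
F5 | step 1 | 5,4'-di-O-acetylapigenin | CC(=O)Oc1ccc(-c2cc(=O)c3c(OC(C)=O)cc(O)cc3o2)cc1
F6 | step 1 | 5,4'-di-O-acetylgenkwanin | COc1cc(OC(C)=O)c2c(=O)cc(-c3ccc(OC(C)=O)cc3)oc2c1
F0 | step 5 | none | none
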